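The examiner sets one flask on the bench and wants a chain length from it.

free monomer 20 mM; initiator 0.5 mol%; time 3.0 min

    free monomer + living end → monomer in chains + living end, rate k1*[living end]*[free monomer] (k1 = 52 /M/s)
    initiator → spent initiator (k2 = 0.0023 /s)
    monomer in chains + living end → free monomer + living end, rate k3*[living end] as long as [monomer in chains] is above zero (k3 = 0.36 /s)
    free monomer + initiator → living end + monomer in chains (k4 = 2.1 /M/s)

- whether the average number of monomer units in a chain (chains begun, living or dead) reaches 40 by 3.0 min (no / yes)
- average number of monomer units in a chain (chains begun, living or dead) at 3.0 min

- the average divides the monomer in chains by the number of chains begun, living and dead together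
- run time (flask): 3.0 min

Where does free monomer stop? Where growth and unzipping balance, at a concentration of k3 over k1, which is a ceiling fraction of 34.6% of the charge. Under those two steps the excess above that level shrinks exponentially, with the area under the living-end curve, times k1, in the exponent.

How many chains? Initiator lasts a mean life of 0.376 min, pseudo-first-order with free monomer held at its charge. It starts chains faster than it spends itself, so I reckon 94.8% of it becomes living ends, a final level of 0.474% of the free monomer charged.

And the rising curve? Replace it by its mean. The final level, lessened by life over run time, makes the mean living end 0.415% of the charge. The mean keeps the area of that curve, and the area is what the exponent holds.

Your answer? Free monomer ends at 64.7% of its charge, and the length is 74.5, so yes.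

But free monomer falls, so your life is too short. Then try free monomer at its end level throughout, with the final level of living ends kept as it was. The life becomes 0.565 min, the mean 0.385%, and the reckoned length 70.8, still more than 40.0.

The forecast answers yes with a length of 75, against my 74.5, holding that “the monomer relaxes toward its ceiling-limited level”.

The simulated flask answers yes with 74.9. It reaches 40.0 at 1.47 min, with 18.4% of the free monomer reacted. Now charge twice the initiator, all other amounts as they are. The reckoned mean living end becomes 0.829% of the charge, the reckoned free monomer ends at 48.5%, and the reckoned length is 54.4. The simulated run with that charge gives 54.7.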